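**Retrosynthetic overview**

1. The route rests on the 1,4 relationship across the cyclohexane ring between the tertiary alcohol oxygen on C1 and the ketone carbon C4. One oxygen atom can span both positions, first as the ring oxygen of a 2-alkyl-5-methoxyfuran and then as the bridge of a 7-oxabicyclo[2.2.1]heptane ketal.
2. Key disconnection: C4–C5 and C6–C1 (retro-[4+2]), giving a furan diene that already carries the palmitoyloxyethyl arm, and phenyl vinyl sulfone as an ethylene equivalent. The diene comes from 2-methoxyfuran, ethylene oxide and palmitoyl chloride.
3. Ring order: the carbocycle is the only ring of the target and is closed in the cycloaddition, together with the temporary oxygen-bridged ring, which is opened again near the end.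
4. The bridged adduct keeps hydrogen on C5 and C6 and could lose its bridge oxygen as water to give an anisole. Its C2=C3 alkene is therefore saturated before acid opens the ketal, and the sulfonyl group, by then alpha to the C4 ketone, is removed last by reduction.

Key step: step 3

Remark on the chemistry: the target has no stereocentre, since C1 lies on the mirror plane of the ring. The bicyclic and sulfonyl-bearing intermediates are therefore carried as racemic diastereomer mixtures and written without stereodescriptors. Ring atoms are labelled as in the target (C1 carbinol, C4 ketone, C5 next to C4, C6 next to C1), and these labels coincide with the bicyclo[2.2.1] numbering of the adduct.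

**Route**

Step 1
Reactants: 1 2-methoxyfuran; 2 ethylene oxide
Product: 4 2-(5-methoxyfuran-2-yl)ethanol, via 5-lithio-2-methoxyfuran 3 (not isolated)
Conditions: n-BuLi (1.05 equiv), THF, −78 → 0 °C; then 2 (solution in THF, 1.5 equiv), −78 °C → rt; H2O quench, neutral work-up
Reagents that add atoms: none
Why: Alpha-lithiation of the furan at C5, the only free position next to the ring oxygen, gives 3, whose SN2 ring opening of ethylene oxide installs the hydroxyethyl arm, and the basic quench spares the acid-labile 2-alkoxyfuran.

Step 2
Reactants: 4 2-(5-methoxyfuran-2-yl)ethanol; 5 palmitoyl chloride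
Product: 6 2-(5-methoxyfuran-2-yl)ethyl palmitate
Conditions: Et3N, DMAP (cat.), CH2Cl2, 0 °C → rt; NaHCO3 wash, Et3N-deactivated SiO2
Reagents that add atoms: none
Why: DMAP-catalysed nucleophilic acyl substitution of a primary alcohol with an acid chloride, run under amine buffering so that the acid-sensitive methoxyfuran survives; no stereocentre is involved.

Step 3
Reactants: 6 2-(5-methoxyfuran-2-yl)ethyl palmitate; 7 phenyl vinyl sulfone
Product: 8 2-[4-methoxy-5-(phenylsulfonyl)-7-oxabicyclo[2.2.1]hept-2-en-1-yl]ethyl palmitate (racemic, endo/exo mixture at C5)
Conditions: 7 (2 equiv), solid K2CO3, PhMe (3 M), 50 °C, sealed tube, dark (CH2Cl2, 10 kbar, 25 °C if conversion stalls); filtration through basic Al2O3, used at once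
Reagents that add atoms: none
Why: This is a normal-electron-demand Diels–Alder reaction, concerted but asynchronous, in which the bond from the alkyl-bearing furan carbon (C1, largest HOMO coefficient of the methoxy-activated diene) to the CH2 terminus of 7 (C6, largest LUMO coefficient) leads and the bond from the methoxy-bearing carbon (C4) to the sulfonyl carbon (C5) follows. The closest known reaction types are the cycloadditions of 2-alkoxyfurans with electron-poor alkenes and of furans with vinyl sulfones under heat or pressure. The six-membered carbocycle C1–C2=C3–C4–C5–C6 is closed by this intermolecular [4+2] cycloaddition, which forms C4–C5 and C6–C1 in one event and turns the furan oxygen into the one-atom bridge of a 7-oxabicyclo[2.2.1]heptene. The three new stereocentres (C1, C4, C5) are not controlled: the two bridgeheads are tied to each other by the bridge, C5 forms as an endo/exo mixture, everything is racemic, and all three disappear in steps 5 and 6. The selectivity needed is regiochemical, sulfur on the carbon next to the ketal carbon, and it follows from the polarisation that the methoxy donor gives the diene; the alkyl-bearing furan carbon has no hydrogen, so the conjugate-addition and rearomatisation path open to 2-methoxyfuran itself is closed. Solid K2CO3 and a non-acidic isolation keep the bridged ketal from opening, which would otherwise lead on by loss of water to an anisole.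

Step 4
Reactants: 8 2-[4-methoxy-5-(phenylsulfonyl)-7-oxabicyclo[2.2.1]hept-2-en-1-yl]ethyl palmitate
Product: 9 2-[4-methoxy-3-(phenylsulfonyl)-7-oxabicyclo[2.2.1]heptan-1-yl]ethyl palmitate (racemic, endo/exo mixture at the sulfonyl carbon)
Conditions: H2 (1 atm), 5% Pd/C, solid K2CO3, EtOAc, 0 °C → rt
Reagents that add atoms: none
Why: Heterogeneous catalytic hydrogenation (syn addition of H2) of the strained oxanorbornene alkene should be fast and leave sulfone, ester and ketal untouched; it creates no stereocentre (C2 and C3 become CH2) and removes both the cycloreversion path and the unsaturation that aromatisation would need once the bridge is opened.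

Step 5
Reactants: 9 2-[4-methoxy-3-(phenylsulfonyl)-7-oxabicyclo[2.2.1]heptan-1-yl]ethyl palmitate
Product: 10 2-[1-hydroxy-4-oxo-3-(phenylsulfonyl)cyclohexyl]ethyl palmitate (racemic, cis/trans mixture)
Conditions: 1 M aq HCl, THF, 25 → 40 °C
Reagents that add atoms: water, SMILES O
Why: Acid-catalysed ketal hydrolysis: protonation of the bridge oxygen, cleavage of its bond to C4 to a methoxy-oxocarbenium ion, capture by water and loss of methanol give the C4 ketone while the former bridge oxygen stays on C1 as the tertiary alcohol; C1 and the sulfonyl carbon of 10 are uncontrolled stereocentres that step 6 erases, and the palmitate should resist dilute acid at this temperature.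

Step 6
Reactants: 10 2-[1-hydroxy-4-oxo-3-(phenylsulfonyl)cyclohexyl]ethyl palmitate
Product: 11 2-(1-hydroxy-4-oxocyclohexyl)ethyl palmitate (target, achiral)
Conditions: Al(Hg) (Al foil amalgamated with 2% aq HgCl2), THF/H2O (9:1), 0 °C → rt
Reagents that add atoms: none
Why: Reductive desulfonylation of a beta-keto sulfone by electron transfer from aluminium amalgam cleaves the C–S bond to an enolate and benzenesulfinate, water protonates the carbon, and the isolated ketone, the ester and the tertiary alcohol are inert; with the sulfonyl group gone the ring regains its mirror plane, so 11 has no stereocentre.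

**Compound list**

1 | 2-methoxyfuran | COc1ccco1 | starting material
2 | ethylene oxide | C1CO1 | starting material
3 | 5-lithio-2-methoxyfuran | [Li]c1ccc(OC)o1 | intermediate (not isolated)
4 | 2-(5-methoxyfuran-2-yl)ethanol | COc1ccc(CCO)o1 | intermediate
5 | palmitoyl chloride | CCCCCCCCCCCCCCCC(Cl)=O | starting material
6 | 2-(5-methoxyfuran-2-yl)ethyl palmitate | CCCCCCCCCCCCCCCC(=O)OCCc1ccc(OC)o1 | intermediate
7 | phenyl vinyl sulfone | C=CS(=O)(=O)c1ccccc1 | starting material
8 | 2-[4-methoxy-5-(phenylsulfonyl)-7-oxabicyclo[2.2.1]hept-2-en-1-yl]ethyl palmitate, racemic endo/exo mixture | COC12C=CC(CCOC(=O)CCCCCCCCCCCCCCC)(CC1S(=O)(=O)c1ccccc1)O2 | intermediate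
9 | 2-[4-methoxy-3-(phenylsulfonyl)-7-oxabicyclo[2.2.1]heptan-1-yl]ethyl palmitate, racemic endo/exo mixture | COC12CCC(CCOC(=O)CCCCCCCCCCCCCCC)(CC1S(=O)(=O)c1ccccc1)O2 | intermediate
10 | 2-[1-hydroxy-4-oxo-3-(phenylsulfonyl)cyclohexyl]ethyl palmitate, racemic cis/trans mixture | CCCCCCCCCCCCCCCC(=O)OCCC1(O)CCC(=O)C(C1)S(=O)(=O)c1ccccc1 | intermediate
11 | 2-(1-hydroxy-4-oxocyclohexyl)ethyl palmitate | CCCCCCCCCCCCCCCC(=O)OCCC1(O)CCC(=O)CC1 | target

**Step count and risks**

Total step count: 6. Longest linear sequence: 6 steps (1 → 4 → 6 → 8 → 9 → 10 → 11).

Steps most likely to fail: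

1. Step 3. The cycloaddition may be too slow at temperatures the adduct tolerates, the adduct may revert to its components, or the oxygen bridge may open and water be lost with aromatisation. Fallback: leave the furan approach and build the same ring by oxidative dearomatisation of a phenol, setting out from palmitoyl chloride 5 and coming back at target 11. 4-(2-Hydroxyethyl)phenol F1 (tyrosol, bought) would be acylated on its aliphatic hydroxyl with 5 in dimethyl carbonate without base, to give 2-(4-hydroxyphenyl)ethyl palmitate F2. Oxidation of F2 with PhI(OAc)2 in MeCN/H2O at 0 °C should deliver the para-quinol 2-(1-hydroxy-4-oxocyclohexa-2,5-dien-1-yl)ethyl palmitate F3. Hydrogenation of both ring alkenes of F3 with H2 over Rh/Al2O3 in EtOAc would give 11.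

2. Step 4. The adduct may be lost before its alkene is saturated, by cycloreversion in solution or by bridge opening on the catalyst surface. Fallback: reverse the order of events, setting out from 8 and coming back at 10. Brief treatment of 8 with oxalic acid on wet SiO2 in CH2Cl2 at 0 °C, where water capture of the oxocarbenium ion should outrun dehydration, would open the ketal to the hydroxy enone 2-[1-hydroxy-4-oxo-5-(phenylsulfonyl)cyclohex-2-en-1-yl]ethyl palmitate F4. The enone alkene of F4 would then be saturated with H2 over Rh/Al2O3 in EtOAc to give 10.

3. Step 5. The sulfonyl group next to the ketal carbon destabilises the oxocarbenium ion, so the opening may be sluggish, and forcing acid may start to cleave the palmitate or ionise the tertiary C1–O bond. Fallback: a non-hydrolytic, dealkylative ketal cleavage, setting out from 9 and coming back at 10. Me3SiI (made from Me3SiCl and NaI in MeCN, −20 → 0 °C) should silylate the bridge oxygen and open it to the methyl oxocarbenium ion, from which iodide removes the methyl group by SN2, leaving the ketone 2-[4-oxo-3-(phenylsulfonyl)-1-(trimethylsilyloxy)cyclohexyl]ethyl palmitate F5. Mild desilylation of F5 (0.1 M aq HCl, THF, 0 °C) would give 10.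

Further compounds
F1 | step 3 | 4-(2-hydroxyethyl)phenol (tyrosol; bought, not made) | OCCc1ccc(O)cc1
F2 | step 3 | 2-(4-hydroxyphenyl)ethyl palmitate | CCCCCCCCCCCCCCCC(=O)OCCc1ccc(O)cc1
F3 | step 3 | 2-(1-hydroxy-4-oxocyclohexa-2,5-dien-1-yl)ethyl palmitate | CCCCCCCCCCCCCCCC(=O)OCCC1(O)C=CC(=O)C=C1
F4 | step 4 | 2-[1-hydroxy-4-oxo-5-(phenylsulfonyl)cyclohex-2-en-1-yl]ethyl palmitate, racemic diastereomer mixture | CCCCCCCCCCCCCCCC(=O)OCCC1(O)C=CC(=O)C(C1)S(=O)(=O)c1ccccc1
F5 | step 5 | 2-[4-oxo-3-(phenylsulfonyl)-1-(trimethylsilyloxy)cyclohexyl]ethyl palmitate, racemic diastereomer mixture | CCCCCCCCCCCCCCCC(=O)OCCC1(O[Si](C)(C)C)CCC(=O)C(C1)S(=O)(=O)c1ccccc1
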